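Start with the easy count: every G that reacts takes one Q, and you subtract. Here is what is known and what is asked.

in all of them: G 20 mM

|  | Q | Z | remark | time |
|---|---|---|---|---|
| noon | 22 mM | 20 mM | run made earlier |  |
| autumn | 22 mM | 30 mM | run made earlier |  |
| flask | 22.0 mM | 40.0 mM |  | 3.0 min |

| run | time / min | E / % | G / % | X / % |
|---|---|---|---|---|
| noon | 0.200 | 9 | 85 | 4 |
| noon | 0.333 | 12 | 77 | 12 |
| noon | 0.500 | 9 | 77 | 15 |
| noon | 0.833 | 2 | 79 | 20 |
| noon | 1.33 | 3 | 71 | 21 |
| noon | 2.50 | 3 | 67 | 34 |
| autumn | 0.200 | 11 | 83 | 5 |
| autumn | 0.333 | 4 | 79 | 13 |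
| autumn | 0.500 | 12 | 75 | 17 |
| autumn | 0.833 | 6 | 76 | 23 |
| autumn | 1.33 | 2 | 73 | 27 |
| autumn | 2.50 | 2 | 65 | 29 |

(scatter of a reading: 2 percentage points)

1. how much E the flask holds at 3.0 min, in percent of the G charged
2. how much G the flask holds at 3.0 min, in percent of the G charged
3. how much X the flask holds at 3.0 min, in percent of the G charged
4. concentration of Q at 3.0 min, in mM



Take the first extreme. Suppose Q goes to G alone. The noon run has lost 6.60 mM of G by 2.50 min, so 15.4 mM of Q stands free, and G's fall should ease merely in that proportion. Now the second extreme. Suppose Q is gone by 0.500 min. Then G should stop at 77 %, yet the noon run goes on to 67 %.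

The truth lies between, and the noon run shows where. If G's fractional fall per minute (a pseudo-first-order constant) follows free Q, then the slow fall over the fast fall gives the free share, the part of the Q charge still free in the slow stretch:

fast fall = 0.813 min⁻¹

slow fall = 0.0696 min⁻¹

free share = 8.56 %

That is far below the first extreme. The readings behind it scatter, and if Q is already dropping during the first 0.200 min, the fast figure reads low, so I take the share as a high estimate, not a bound. For this flask, my reckoning gives

Q at 3.0 min, high estimate = 1.88 mM

with G near 64.7 %. By this reckoning, about 13.5 mM of Q in the noon run would sit where no reading looks.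

The forecast gives E 3 %, G 64 %, X 33 % and Q 14 mM, on the ground “One Q per G converted leaves about 15 mM”.

The flask gives 0.612 mM of Q, with G 64.3 %, X 34.4 % and E 1.24 %. At that time, L, a species no reading showed, stands at 14.2 mM. The free Q is a third of the high estimate, or 2.78 % of its charge.

    G + Q ⇌ Z + E (K = 63.0, k = 1.90 M⁻¹ s⁻¹)
    E + Q ⇌ Z + D (K = 1.60, k = 6.10 M⁻¹ s⁻¹)
    E → X (k = 0.0610 s⁻¹)
    Q ⇌ L (K = 20.0, k = 0.140 s⁻¹)

Take a neighbour flask charged with 55 mM of Q. The free share read from the noon run gives a high estimate of 4.71 mM, and the share computed for the first flask gives 1.53 mM. Computed, that neighbour holds 1.82 mM of Q, less than the high estimate, with G at 30.7 %.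

(The data are calculated for substances that don't exist; scatter was added.)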